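## Structural features

The target is a depsidone: ring A (the methoxy arene) and ring B are held together by a diaryl ether oxygen and by an aryl ester, these two links close the seven-membered dioxepinone ring C, and a five-membered lactone-lactol (a 3-hydroxyphthalide) is fused to ring B. Going round ring A the substituents are OMe, H, CH3, the ester carbonyl, the ether oxygen and CH2OH; ring B has no hydrogen and carries the ether oxygen, the ester oxygen, CH3, OH, the lactone carbonyl and the lactol carbon. The lactol carbon is the only stereocentre; it is (R), has no stereogenic neighbour, and can invert by opening to the formyl acid, so it has to be set last and released under neutral conditions. The fragile groups are this lactol, the aryl ester of ring C (an activated ester, open to base and nucleophiles), the benzylic alcohol on ring A (between two ring oxygens, so it ionises easily in acid and is lost on hydrogenolysis) and the free phenol. The real difficulty lies in the two bonds of ring C: the ester joins an acyl carbon flanked by CH3 and O on ring A to an oxygen on a ring B carbon flanked by CH3 and O, and the ether is tetra-ortho-substituted. The key step uses the fact that ring A, with carboxyl, O, CH2O carbon, O, H and CH3 in sequence, is an orsellinate-type resorcylate, a folded tetraketide: its ester can be made from an unhindered acylketene on the ring B oxygen before ring A exists, and ring A is then closed by an aldol bond between the carboxyl-bearing and the methyl-bearing carbons.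

## Logic of the disconnections

26 back to 23. The cuts are the acyl C–O bond on the lactol oxygen (to 25), the Si–O bond (to 24) and, as a transform, the stereocentre itself (to racemic 23). The lactol centre is configurationally safe only as an acylal, so it is carried as the propanoate while the silyl ether is removed, and one neutral enzymatic step is left for the end. The gain is that everything before 23 is done on racemic or achiral material. The demand is that the acylation of 23 is a dynamic kinetic resolution that funnels both lactol enantiomers into 24, and that the last step breaks the acyl–oxygen bond and not a bond at the stereocentre.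

23 back to 21. The cuts are the two O–allyl bonds, one on the ring B carboxyl and one on the ring B phenol. Once the acid is free it adds to the neighbouring aldehyde, so the lactol needs no step of its own. The gain is that ring B stays non-acidic and non-chelating through all earlier steps. The demand is a deallylation that spares the ring C ester, the aldehyde and the benzylic silyl ether, which rules out acid and amines.

21 back to 20. The cut is the diaryl ether C–O bond of ring C, between the ring A oxygen and the ring B carbon next to the formyl group. With the ester already in place the closure is intramolecular, and the ring B carbon carries fluorine ortho to an aldehyde. The gain is that the seven-membered ring opens to an acyclic depside. The demand is that fluoride displacement beats ipso attack at the ester-bearing ring B carbon and cleavage of the aryl ester.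

20 back to 18. Only functional groups change: the aldehyde goes back to its dimethyl acetal (19) and the O–CH3 bond on ring A is cut (18). The acetal keeps the aldehyde away from ketene and enolate chemistry. Methylation is placed after ring A formation because the two ring A hydroxyls then differ, one being chelated to the ester carbonyl. The demand is clean mono-methylation of the non-chelated oxygen.

18 back to 7 and 15. The cuts are the ester C–O bond and the ring A C–C bond between the carboxyl-bearing carbon and the methyl-bearing carbon. The ester is cut here because it is the most hindered bond of the target and is trivial at the ketene stage. The gain is the largest of the route: one whole ring and the depside link fall away, leaving a linear tetraketide equivalent 7 and a single phenol 15. The demand is that 15 has exactly one free hydroxyl, that its other groups survive 110 °C and carbonate, and that the triketo ester closes by aldol and not by acyl substitution or β-elimination.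

7 back to 1. The cuts are the C–C bond to the terminal acetyl group (5), the C–C bond to the first acetyl group (3) and the C–C bond to the CH2O carbon (1). Each is a reaction of a dioxinone enolate with a simple electrophile, so the whole chain comes from one cheap heterocycle. The demand is that enolates that carry a β-silyloxy group are kept cold and short-lived.

15 back to 8. The cuts are the C–CHO bond (12), the two O-protecting bonds (11, 10), the C–F bond (9) and the ester O–allyl bond (8). The formyl carbon is introduced at the only ring C–H, which lies between fluorine and the ester, so its position is fixed by the substrate; oxidising one of two ring methyl groups would not be regiochemically secured. The demand is that fluorination goes to the one doubly activated position and that the two phenols are told apart by the hydrogen bond to the ester.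

## Other disconnections considered

Alternative 1: The cut is the ester O–aryl bond of ring C, made last from the diaryl ether carboxylic acid A2, whose ring B has a free phenol para to the ether oxygen and a hydrogen next to it. In the forward step the trivalent iodine reagent PhI(OAc)2 oxidises that phenol, the carboxyl adds to the para carbon to give the spiro quinone monoketal lactone A3, and acid then moves the acyloxy group to the neighbouring CH carbon with rearomatisation, giving the depsidone A1.
- In its favour: the ether is made first, between open partners, which is the better way to that bond than a seven-membered fluoride displacement. Ring C is closed without base, so neither a Smiles pathway nor ester cleavage threatens, and the spirolactonisation is a six-membered closure.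
- Against it here: A2 requires both heavily substituted rings to be built separately and joined through a tetra-ortho-substituted ether. In the rearrangement of A3 either ketal oxygen can migrate, and migration of the aryloxy instead of the acyloxy group would give the isomer with ester and ether interchanged; nothing in the structure decides this. A1 still carries a methyl ester and an acetate that must be removed beside the ring C ester.
- Comparison: on the lactol the two plans are equal, since both end with the same resolution problem. On the ether bond and on the mildness of ring C closure the alternative is the better. On mechanism the chosen plan has fewer open regiochemical questions, because its ring-forming aldol is fixed by ring size. On step economy the alternative is probably somewhat longer, since two complete arenes are needed before the key step.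

Alternative 2: The cuts are two C–C bonds of ring B. The aryloxy bis(silyloxy) diene A5, carried on the ring A phenol oxygen, adds to the ynoate A6 and the adduct aromatises by loss of methanol to the diaryl ether A4 with ring B complete.
- In its favour: a fully substituted ring B arises in one step with every substituent placed by the polarity of the partners, and no fluorination or metalation is needed. The ether oxygen is attached early by simple O-alkylation, which is better than the chosen route to that bond.
- Against it here: A5 is a crowded, hydrolytically labile ketene acetal diene of undefined geometry, and its cycloaddition with an internal ynoate needs heat. A4 leaves the hindered ring C ester still to be made, by lactonising a di-ortho-substituted acid onto a flanked phenol, which is the very bond that the chosen plan makes at the ketene stage.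
- Comparison: in convergence the two are equal. The alternative is better for the ether and worse for the ester. Its mechanism is sound in principle, but the preparation of A5 is the weak point. Step economy is about equal.

Alternative 3: The cuts are three C–C bonds of ring A. The ring B diyne A8 (an aryl ynol ether and a but-2-ynoate ester on neighbouring oxygens) is joined with methoxyethyne A9 by the cationic monovalent rhodium catalyst [Rh(cod)2]BF4 with BINAP to give the protected depsidone A7, closing ring A and ring C at once.
- In its favour: this is the most convergent plan. Both links of ring C are made beforehand as unhindered bonds, the ester by acylation with butynoic acid, which is the same advantage as in the chosen plan, so no fluoride displacement and no lactonisation are needed. On paper it is the shortest route and here it is the better of the two.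
- Against it here: the aryl ynol ether has to be made on a hindered phenol and is sensitive. The two tethered alkynes must close a seven-membered ring in the metallacycle, which is less favourable than the five- and six-membered tethers on which such cyclotrimerisations rely. A9 is volatile, can enter in two orientations and can trimerise with itself. The chiral ligand has nothing to control.
- Comparison: on structure the alternative is the better (two rings and three bonds against one ring and two bonds). On mechanism it is less secure, since the orientation of the third alkyne and the medium-ring tether are open, while the chosen aldol is fixed by a six-membered transition state. On step economy it is better if the key step works.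

Key step: step 10

Assumptions (remarks on the chemistry):
- The free lactol is taken to hold its configuration in neutral, base-free media; with base it racemises through the open formyl carboxylate, which step 15 uses and step 17 avoids.
- The sense of induction of the acyl-transfer catalyst on this lactol is not known in advance; the antipode that delivers the (R)-acylal is meant.
- Ring B is carried as allyl ester and allyl ether: a tert-butyl ester next to the acetal would be lost in the acid steps (carbonyl capture of the oxocarbenium ion, loss of isobutene), and acid at the end would endanger the benzylic oxygen on ring A. The connectivity of the two key-step partners needs no correction: the silyloxymethyl-bearing carbon of 7 becomes the ring A carbon between the two hydroxyls.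

## Route

Step 1
Reactants: 1 2,2,6-trimethyl-4H-1,3-dioxin-4-one
Product: 3 2,2-dimethyl-6-(2-{[tri(propan-2-yl)silyl]oxy}ethyl)-4H-1,3-dioxin-4-one, via lithium dienolate 2 (not isolated)
Conditions: LiN(i-Pr)2, THF, −78 °C; i-Pr3SiOCH2Cl, DMPU, −78 → −40 °C
Reagents that add atoms: (triisopropylsiloxy)methyl chloride, CC(C)[Si](OCCl)(C(C)C)C(C)C
Why: Alkylation of a lithium dienolate; the dienolate of 1 takes reactive halides at its exocyclic γ-carbon, and the chloromethyl silyl ether is reactive enough to alkylate at −78 °C before the dienolate fragments; no stereocentre is formed.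

Step 2
Reactants: 3 2,2-dimethyl-6-(2-{[tri(propan-2-yl)silyl]oxy}ethyl)-4H-1,3-dioxin-4-one
Product: 5 rac-2,2-dimethyl-6-(3-oxo-1-{[tri(propan-2-yl)silyl]oxy}butan-2-yl)-4H-1,3-dioxin-4-one, via silyloxyethyl dienolate 4 (not isolated)
Conditions: LiN(i-Pr)2, THF, −78 °C; MeC(O)N(OMe)Me, −78 → −40 °C; AcOH, −78 °C
Reagents that add atoms: N-methoxy-N-methylacetamide, CC(=O)N(C)OC
Why: Claisen-type acylation of the γ-dienolate; the chelated tetrahedral lithium adduct of the N-methoxy-N-methylamide survives until the cold acidic quench, so the acidic hydrogen next to the silyloxymethyl group of 5 never meets base and silanolate is not eliminated; the new centre is racemic and is lost in step 10.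

Step 3
Reactants: 5 rac-2,2-dimethyl-6-(3-oxo-1-{[tri(propan-2-yl)silyl]oxy}butan-2-yl)-4H-1,3-dioxin-4-one
Product: 7 rac-6-(3,5-dioxo-1-{[tri(propan-2-yl)silyl]oxy}hexan-2-yl)-2,2-dimethyl-4H-1,3-dioxin-4-one, via dilithium dianion 6 (not isolated)
Conditions: LiN(i-Pr)2 (2.3 equiv), THF, −78 °C; MeC(O)N(OMe)Me, −78 → −40 °C; AcOH, −78 °C
Reagents that add atoms: N-methoxy-N-methylacetamide, CC(=O)N(C)OC
Why: Claisen condensation of a keto-dioxinone dianion; the first equivalent of base removes the doubly activated γ-hydrogen and the second the terminal methyl hydrogen, and the more basic terminal carbanion of 6 is the one that adds to the amide; the low temperature keeps the γ-enolate from expelling silanolate, and 7 is used at once because diketo-dioxinones aromatise with base.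

Step 4
Reactants: 8 2,4-dihydroxy-3-methylbenzoic acid
Product: 9 prop-2-en-1-yl 2,4-dihydroxy-3-methylbenzoate
Conditions: allyl bromide, KHCO3, DMF, rt → 40 °C
Reagents that add atoms: allyl bromide, C=CCBr
Why: SN2 O-alkylation of the carboxylate; hydrogen carbonate deprotonates only the acid, so both phenols stay free; the allyl ester is inert to acid, carbonate and 110 °C and leaves under neutral conditions in step 14.

Step 5
Reactants: 9 prop-2-en-1-yl 2,4-dihydroxy-3-methylbenzoate
Product: 10 prop-2-en-1-yl 5-fluoro-2,4-dihydroxy-3-methylbenzoate
Conditions: Selectfluor [1-chloromethyl-4-fluoro-1,4-diazoniabicyclo[2.2.2]octane bis(tetrafluoroborate)], MeCN, 0 °C → rt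
Reagents that add atoms: Selectfluor, F[N+]12CC[N+](CCl)(CC1)CC2.F[B-](F)(F)F.F[B-](F)(F)F
Why: Electrophilic aromatic fluorination; C-5 is the only ring position activated by both hydroxyls (ortho to the 4-OH, para to the 2-OH), C-3 is blocked by methyl and C-6 is meta to both; the isolated allyl double bond does not react with the N–F reagent at this temperature.

Step 6
Reactants: 10 prop-2-en-1-yl 5-fluoro-2,4-dihydroxy-3-methylbenzoate
Product: 11 prop-2-en-1-yl 5-fluoro-2-hydroxy-4-(methoxymethoxy)-3-methylbenzoate
Conditions: MOMCl (1.1 equiv), i-Pr2NEt, CH2Cl2, 0 °C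
Reagents that add atoms: chloromethyl methyl ether, COCCl
Why: Williamson-type O-alkylation; the 2-OH is locked in a hydrogen bond to the ester carbonyl, so only the 4-OH, further acidified by the ortho fluorine, reacts; this MOM group is temporary and marks the oxygen that will capture the ketene.

Step 7
Reactants: 11 prop-2-en-1-yl 5-fluoro-2-hydroxy-4-(methoxymethoxy)-3-methylbenzoate
Product: 12 prop-2-en-1-yl 5-fluoro-4-(methoxymethoxy)-3-methyl-2-(prop-2-en-1-yloxy)benzoate
Conditions: allyl bromide, K2CO3, DMF, 50 °C
Reagents that add atoms: allyl bromide, C=CCBr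
Why: Williamson allylation of the chelated phenol under forcing carbonate conditions; this ether later leaves in the same palladium step as the allyl ester.

Step 8
Reactants: 12 prop-2-en-1-yl 5-fluoro-4-(methoxymethoxy)-3-methyl-2-(prop-2-en-1-yloxy)benzoate
Product: 14 prop-2-en-1-yl 5-fluoro-6-formyl-4-(methoxymethoxy)-3-methyl-2-(prop-2-en-1-yloxy)benzoate, via arylmagnesium chloride 13 (not isolated)
Conditions: (2,2,6,6-tetramethylpiperidin-1-yl)MgCl·LiCl, THF, −20 °C; DMF, −20 → 0 °C; aq. NH4Cl
Reagents that add atoms: N,N-dimethylformamide, CN(C)C=O
Why: Directed ortho-magnesiation then formylation; C-6–H is the only ring hydrogen and lies between fluorine and the ester, which both acidify and direct; the hindered magnesium amide tolerates the ester and the allyl groups, and the cold keeps the ortho-fluoro arylmagnesium from eliminating to an aryne.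

Step 9
Reactants: 14 prop-2-en-1-yl 5-fluoro-6-formyl-4-(methoxymethoxy)-3-methyl-2-(prop-2-en-1-yloxy)benzoate
Product: 15 prop-2-en-1-yl 6-(dimethoxymethyl)-5-fluoro-4-hydroxy-3-methyl-2-(prop-2-en-1-yloxy)benzoate
Conditions: HC(OMe)3, MeOH, TsOH·H2O (cat.), 45 °C; Et3N
Reagents that add atoms: trimethyl orthoformate, COC(OC)OC; methanol, CO
Why: Acid-catalysed acetalisation with orthoformate as water scavenger and, in the same pot, transacetalisation of the phenolic MOM ether to dimethoxymethane; the allyl ester and allyl ether are inert to acidic methanol, and a primary allyl ester does not collapse onto the neighbouring oxocarbenium ion as a tert-butyl ester would.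

Step 10
Reactants: 7 rac-6-(3,5-dioxo-1-{[tri(propan-2-yl)silyl]oxy}hexan-2-yl)-2,2-dimethyl-4H-1,3-dioxin-4-one; 15 prop-2-en-1-yl 6-(dimethoxymethyl)-5-fluoro-4-hydroxy-3-methyl-2-(prop-2-en-1-yloxy)benzoate
Product: 18 prop-2-en-1-yl 4-{[2,4-dihydroxy-6-methyl-3-({[tri(propan-2-yl)silyl]oxy}methyl)benzoyl]oxy}-6-(dimethoxymethyl)-5-fluoro-3-methyl-2-(prop-2-en-1-yloxy)benzoate, via acylketene 16 (not isolated), via triketo aryl ester 17 (not isolated)
Conditions: 7 (1.2 equiv), PhMe, 110 °C; then Cs2CO3, THF, 0 °C → rt; AcOH
Reagents that add atoms: none
Why: Heating 7 releases acetone by retro-[4+2] and gives acylketene 16, which the phenol of 15, the only free hydroxyl in either partner, captures to the aryl β-keto ester 17, so the ester C–O bond forms at an unhindered sp carbon without a coupling reagent. Cs2CO3 then enolises the methylene between the ester and the first ketone, this carbon adds to the terminal methyl ketone in a 6-(enolexo)-exo-trig aldol closure, and loss of water with enolisation of the two remaining ring ketones gives aromatic ring A, the second new bond being the C–C bond between the carboxyl-bearing and the methyl-bearing carbons. The closest known reaction type is thermolysis of diketo-dioxinones in the presence of alcohols or phenols followed by base-mediated aldol aromatisation of the 3,5,7-triketo esters to resorcylates. No stereocentre is created, and the racemic centre of 7 ends as the planar carbon that carries the silyloxymethyl group between the two ring A hydroxyls. Three selectivities are needed: capture by the phenol must outrun ketene dimerisation and internal O-acylation by an enol of 16, helped by running concentrated with 15 present from the start; aldol closure must beat Claisen-type attack of the far methylene on the aryl ester, favoured by mild carbonate, an aprotic medium and the higher acidity of the ester-flanked methylene; and the enolate at the silyloxymethyl-bearing carbon must not expel silanolate, which the bulky silyl group, the low temperature and the fast, irreversible aromatisation guard against. The acetal, the aryl fluoride and both allyl groups of 15 are inert to 110 °C and to carbonate.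

Step 11
Reactants: 18 the depside of step 10 with two free ring A hydroxyls
Product: 19 prop-2-en-1-yl 6-(dimethoxymethyl)-5-fluoro-4-{[2-hydroxy-4-methoxy-6-methyl-3-({[tri(propan-2-yl)silyl]oxy}methyl)benzoyl]oxy}-3-methyl-2-(prop-2-en-1-yloxy)benzoate
Conditions: MeI (1.2 equiv), K2CO3, acetone, 0 °C → rt
Reagents that add atoms: iodomethane, CI
Why: Williamson methylation; the ring A 2-OH is chelated to the depside carbonyl and the 4-OH is not, so one equivalent of MeI methylates the para oxygen only; the di-ortho-substituted aryl ester is inert to carbonate in acetone.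

Step 12
Reactants: 19 the 4-O-methyl depside dimethyl acetal
Product: 20 prop-2-en-1-yl 5-fluoro-6-formyl-4-{[2-hydroxy-4-methoxy-6-methyl-3-({[tri(propan-2-yl)silyl]oxy}methyl)benzoyl]oxy}-3-methyl-2-(prop-2-en-1-yloxy)benzoate
Conditions: TsOH·H2O (cat.), acetone/H2O 10:1, rt
Reagents that add atoms: water, O
Why: Acid-catalysed acetal hydrolysis by exchange with wet acetone; the dimethyl acetal is the most acid-labile group present, while the silyl ether, the allyl groups and the hindered aryl ester are untouched at room temperature.

Step 13
Reactants: 20 the fluoro aldehyde depside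
Product: 21 prop-2-en-1-yl 6-formyl-3-methoxy-1,9-dimethyl-11-oxo-8-(prop-2-en-1-yloxy)-4-({[tri(propan-2-yl)silyl]oxy}methyl)-11H-dibenzo[b,e][1,4]dioxepine-7-carboxylate
Conditions: Cs2CO3, DMF (0.01 M), 60 °C
Reagents that add atoms: none
Why: Intramolecular nucleophilic aromatic substitution (addition–elimination); the ring A phenoxide attacks the fluorine-bearing carbon, activated by the ortho formyl group and by fluorine itself, through a seven-membered transition state; high dilution suppresses intermolecular reaction, and ipso attack at the ester-bearing carbon (Smiles pathway) should be slower because that carbon has only a para ester as activator and a poorer nucleofuge.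

Step 14
Reactants: 21 the protected depsidone aldehyde
Product: 23 racemic lactol: 21 with the allyl ester and allyl ether removed and the 7-carboxyl closed onto the 6-formyl group as a 3-hydroxyphthalide; ring B phenol free, silyl ether kept, via formyl carboxylic acid 22 (not isolated)
Conditions: Pd(PPh3)4 (5 mol %), TolSO2Na, THF/H2O 10:1, rt; aq. NaH2PO4
Reagents that add atoms: none
Why: Palladium-catalysed allyl transfer (Tsuji–Trost type) to the sulfinate removes the allyl ester and the allyl aryl ether under neutral conditions; the freed acid 22 adds to the neighbouring aldehyde and the lactol closes by ring–chain tautomerism, racemic at this stage; sulfinate is chosen as acceptor because it neither condenses with the aldehyde nor attacks the ring C ester.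

Step 15
Reactants: 23 racemic lactol
Product: 24 (R)-acylal: the O-propanoyl derivative of 23 at the lactol oxygen, (R) at the acylal carbon
Conditions: benzotetramisole [2-phenyl-2,3-dihydroimidazo[2,1-b][1,3]benzothiazole] (10 mol %; catalyst antipode chosen for the (R)-acylal), (EtCO)2O, i-Pr2NEt, CHCl3, 0 °C
Reagents that add atoms: propanoic anhydride, CCC(=O)OC(=O)CC
Why: Acylative dynamic kinetic resolution of a lactol; the amine base interconverts the lactol enantiomers through the open formyl carboxylate and the chiral isothiourea acyl-transfer catalyst propanoylates one of them faster, so the material converges on the (R)-acylal, in which the centre is fixed; the stereocentre is set here by the catalyst, and the chelated, flanked phenol should stay free (any phenol ester would be cleaved in step 17).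

Step 16
Reactants: 24 (R)-acylal silyl ether
Product: 25 (R)-acylal with free hydroxymethyl group on ring A
Conditions: HF·pyridine, pyridine, THF, 0 °C → rt
Reagents that add atoms: none
Why: Fluoride-induced Si–O cleavage under buffered, weakly acidic conditions that the acylal, the ring C ester and the new benzylic alcohol tolerate; the stereocentre is an acylal carbon at this point and cannot ring-open.

Step 17
Reactants: 25 (R)-acylal alcohol
Product: 26 target, (R)-lactol (CNP0367167.1)
Conditions: immobilised Candida antarctica lipase B, n-BuOH, t-BuOMe, 30 °C
Reagents that add atoms: none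
Why: Lipase-catalysed alcoholysis (serine-hydrolase acyl transfer); the enzyme cleaves the acyl–oxygen bond of the propanoate, so no bond at the stereocentre breaks and the (R)-configuration is retained; the medium is neutral and free of base, which keeps the liberated lactol from racemising, and phthalidyl esters are established esterase substrates.

## Compound list

1 | 2,2,6-trimethyl-4H-1,3-dioxin-4-one | CC1=CC(=O)OC(C)(C)O1 | starting material
2 | lithium 2,2-dimethyl-6-methylidene-6H-1,3-dioxin-4-olate (dienolate of 1) | [Li+].C=C1C=C([O-])OC(C)(C)O1 | intermediate (not isolated)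
3 | 2,2-dimethyl-6-(2-{[tri(propan-2-yl)silyl]oxy}ethyl)-4H-1,3-dioxin-4-one | CC(C)[Si](OCCC1=CC(=O)OC(C)(C)O1)(C(C)C)C(C)C | intermediate
4 | lithium 2,2-dimethyl-6-(2-{[tri(propan-2-yl)silyl]oxy}ethylidene)-6H-1,3-dioxin-4-olate (dienolate of 3) | [Li+].[O-]C1=CC(=CCO[Si](C(C)C)(C(C)C)C(C)C)OC(C)(C)O1 | intermediate (not isolated)
5 | rac-2,2-dimethyl-6-(3-oxo-1-{[tri(propan-2-yl)silyl]oxy}butan-2-yl)-4H-1,3-dioxin-4-one | CC(=O)C(CO[Si](C(C)C)(C(C)C)C(C)C)C1=CC(=O)OC(C)(C)O1 | intermediate
6 | dilithium dianion of 5 (γ-enolate and terminal methyl enolate) | [Li+].[Li+].C=C([O-])C(CO[Si](C(C)C)(C(C)C)C(C)C)=C1C=C([O-])OC(C)(C)O1 | intermediate (not isolated)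
7 | rac-6-(3,5-dioxo-1-{[tri(propan-2-yl)silyl]oxy}hexan-2-yl)-2,2-dimethyl-4H-1,3-dioxin-4-one | CC(=O)CC(=O)C(CO[Si](C(C)C)(C(C)C)C(C)C)C1=CC(=O)OC(C)(C)O1 | intermediate
8 | 2,4-dihydroxy-3-methylbenzoic acid | Cc1c(O)ccc(C(=O)O)c1O | starting material
9 | prop-2-en-1-yl 2,4-dihydroxy-3-methylbenzoate | C=CCOC(=O)c1ccc(O)c(C)c1O | intermediate
10 | prop-2-en-1-yl 5-fluoro-2,4-dihydroxy-3-methylbenzoate | C=CCOC(=O)c1cc(F)c(O)c(C)c1O | intermediate
11 | prop-2-en-1-yl 5-fluoro-2-hydroxy-4-(methoxymethoxy)-3-methylbenzoate | C=CCOC(=O)c1cc(F)c(OCOC)c(C)c1O | intermediate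
12 | prop-2-en-1-yl 5-fluoro-4-(methoxymethoxy)-3-methyl-2-(prop-2-en-1-yloxy)benzoate | C=CCOC(=O)c1cc(F)c(OCOC)c(C)c1OCC=C | intermediate
13 | C-6 arylmagnesium chloride of 12, LiCl complex | C=CCOC(=O)c1c([Mg]Cl)c(F)c(OCOC)c(C)c1OCC=C.[Li+].[Cl-] | intermediate (not isolated)
14 | prop-2-en-1-yl 5-fluoro-6-formyl-4-(methoxymethoxy)-3-methyl-2-(prop-2-en-1-yloxy)benzoate | C=CCOC(=O)c1c(C=O)c(F)c(OCOC)c(C)c1OCC=C | intermediate
15 | prop-2-en-1-yl 6-(dimethoxymethyl)-5-fluoro-4-hydroxy-3-methyl-2-(prop-2-en-1-yloxy)benzoate | C=CCOC(=O)c1c(C(OC)OC)c(F)c(O)c(C)c1OCC=C | intermediate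
16 | 4-({[tri(propan-2-yl)silyl]oxy}methyl)oct-1-ene-1,3,5,7-tetrone (acylketene) | O=C=CC(=O)C(CO[Si](C(C)C)(C(C)C)C(C)C)C(=O)CC(C)=O | intermediate (not isolated)
17 | 3-(allyloxy)-4-(allyloxycarbonyl)-5-(dimethoxymethyl)-6-fluoro-2-methylphenyl 3,5,7-trioxo-4-({[tri(propan-2-yl)silyl]oxy}methyl)octanoate | CC(=O)CC(=O)C(CO[Si](C(C)C)(C(C)C)C(C)C)C(=O)CC(=O)Oc1c(C)c(OCC=C)c(C(=O)OCC=C)c(C(OC)OC)c1F | intermediate (not isolated)
18 | prop-2-en-1-yl 4-{[2,4-dihydroxy-6-methyl-3-({[tri(propan-2-yl)silyl]oxy}methyl)benzoyl]oxy}-6-(dimethoxymethyl)-5-fluoro-3-methyl-2-(prop-2-en-1-yloxy)benzoate | Cc1cc(O)c(CO[Si](C(C)C)(C(C)C)C(C)C)c(O)c1C(=O)Oc1c(C)c(OCC=C)c(C(=O)OCC=C)c(C(OC)OC)c1F | intermediate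
19 | prop-2-en-1-yl 6-(dimethoxymethyl)-5-fluoro-4-{[2-hydroxy-4-methoxy-6-methyl-3-({[tri(propan-2-yl)silyl]oxy}methyl)benzoyl]oxy}-3-methyl-2-(prop-2-en-1-yloxy)benzoate | Cc1cc(OC)c(CO[Si](C(C)C)(C(C)C)C(C)C)c(O)c1C(=O)Oc1c(C)c(OCC=C)c(C(=O)OCC=C)c(C(OC)OC)c1F | intermediate
20 | prop-2-en-1-yl 5-fluoro-6-formyl-4-{[2-hydroxy-4-methoxy-6-methyl-3-({[tri(propan-2-yl)silyl]oxy}methyl)benzoyl]oxy}-3-methyl-2-(prop-2-en-1-yloxy)benzoate | Cc1cc(OC)c(CO[Si](C(C)C)(C(C)C)C(C)C)c(O)c1C(=O)Oc1c(C)c(OCC=C)c(C(=O)OCC=C)c(C=O)c1F | intermediate
21 | prop-2-en-1-yl 6-formyl-3-methoxy-1,9-dimethyl-11-oxo-8-(prop-2-en-1-yloxy)-4-({[tri(propan-2-yl)silyl]oxy}methyl)-11H-dibenzo[b,e][1,4]dioxepine-7-carboxylate | COc1cc(C)c2c(c1CO[Si](C(C)C)(C(C)C)C(C)C)Oc1c(c(C)c(OCC=C)c(C(=O)OCC=C)c1C=O)OC2=O | intermediate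
22 | 6-formyl-8-hydroxy-3-methoxy-1,9-dimethyl-11-oxo-4-({[tri(propan-2-yl)silyl]oxy}methyl)-11H-dibenzo[b,e][1,4]dioxepine-7-carboxylic acid | COc1cc(C)c2c(c1CO[Si](C(C)C)(C(C)C)C(C)C)Oc1c(c(C)c(O)c(C(=O)O)c1C=O)OC2=O | intermediate (not isolated)
23 | racemic lactol: the 3-hydroxyphthalide tautomer of 22 (7-carboxyl closed onto the 6-formyl carbon), phenol free, silyl ether kept | COc1cc(C)c2c(c1CO[Si](C(C)C)(C(C)C)C(C)C)Oc1c(c(C)c(O)c3c1C(O)OC3=O)OC2=O | intermediate
24 | (R)-O-propanoyl lactol (acylal) of 23, silyl ether kept | COc1cc(C)c2c(c1CO[Si](C(C)C)(C(C)C)C(C)C)Oc1c(c(C)c(O)c3c1[C@H](OC(=O)CC)OC3=O)OC2=O | intermediate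
25 | (R)-O-propanoyl lactol with free ring A hydroxymethyl group | COc1cc(C)c2c(c1CO)Oc1c(c(C)c(O)c3c1[C@H](OC(=O)CC)OC3=O)OC2=O | intermediate
26 | target: depsidone with ring A OMe, CH3 and CH2OH, ring B CH3, OH and fused (R)-3-hydroxyphthalide | COc1cc(C)c2c(c1CO)Oc1c(c(C)c(O)c3c1[C@H](O)OC3=O)OC2=O | target

## Step count and risks

Total step count: 17. Longest linear sequence: 14 steps (8 to 26, steps 4 to 17); the dioxinone branch (steps 1 to 3) joins at step 10.

Steps least certain to work:

Step 10 (key step). The acylketene may be diverted before the hindered, fluorine-acidified phenol captures it, by dimerisation or by internal O-acylation to a pyranone. At the carbonate stage, silanolate may be lost by β-elimination, or the chain may close in the Claisen sense with expulsion of the aryloxide. Fallback, from 7 (with 15) and back at 19: ring A is made before the ester. Et3N in CH2Cl2 aromatises 7 with its acetonide intact to 7-hydroxy-2,2,5-trimethyl-8-({[tri(propan-2-yl)silyl]oxy}methyl)-4H-1,3-benzodioxin-4-one F1. MeI and K2CO3 give 7-methoxy-2,2,5-trimethyl-8-({[tri(propan-2-yl)silyl]oxy}methyl)-4H-1,3-benzodioxin-4-one F2. Irradiation of F2 at 300 nm with 15 in CH2Cl2 extrudes acetone and the quinoketene is captured by the phenol to give 19 directly.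

Step 1. The dienolate may be alkylated twice after proton exchange with the product, or at oxygen or the ring α-carbon, and it fragments if warmed. Fallback, from 1 and back at 3: LiN(i-Pr)2 and Me3SiCl convert 1 into [(2,2-dimethyl-6-methylidene-6H-1,3-dioxin-4-yl)oxy]trimethylsilane F3. A vinylogous Mukaiyama aldol addition to formaldehyde (1,3,5-trioxane, TiCl4, CH2Cl2, −78 °C) gives 6-(2-hydroxyethyl)-2,2-dimethyl-4H-1,3-dioxin-4-one F4, and i-Pr3SiCl with imidazole gives 3.

Step 3. The dianion carries its first negative charge on the carbon next to the silyloxymethyl group, so silanolate may be eliminated; acylation may also stop short through proton transfer. Fallback, from 3 and back at 7, replacing steps 2 and 3 by one C–C bond formation without a dianion: ethyl (2-methyl-1,3-dioxolan-2-yl)acetate, MeNH(OMe)·HCl and i-PrMgCl give N-methoxy-N-methyl-2-(2-methyl-1,3-dioxolan-2-yl)acetamide F5. The dienolate 4 adds to F5 to give 2,2-dimethyl-6-[4-(2-methyl-1,3-dioxolan-2-yl)-3-oxo-1-{[tri(propan-2-yl)silyl]oxy}butan-2-yl]-4H-1,3-dioxin-4-one F6, and dilute aqueous HCl in acetone frees the second ketone to give 7.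

Step 13. The ring closure may be outrun by ipso attack of the same phenoxide at the ester-bearing ring B carbon (Smiles rearrangement to a diaryl ether acid) or by cleavage of the aryl ester, because the fluorine-bearing carbon has a para alkoxy donor and only one ortho acceptor. Fallback, from 9 and back at 21, replacing addition–elimination by copper-catalysed coupling in a bromo series:
- NBS in MeCN gives prop-2-en-1-yl 5-bromo-2,4-dihydroxy-3-methylbenzoate F7.
- The operations of steps 6 to 9 then give in turn prop-2-en-1-yl 5-bromo-2-hydroxy-4-(methoxymethoxy)-3-methylbenzoate F8, prop-2-en-1-yl 5-bromo-4-(methoxymethoxy)-3-methyl-2-(prop-2-en-1-yloxy)benzoate F9, prop-2-en-1-yl 5-bromo-6-formyl-4-(methoxymethoxy)-3-methyl-2-(prop-2-en-1-yloxy)benzoate F10 and prop-2-en-1-yl 5-bromo-6-(dimethoxymethyl)-4-hydroxy-3-methyl-2-(prop-2-en-1-yloxy)benzoate F11.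
- Ketene capture with 7 as in step 10 gives the bromo depside with two free ring A hydroxyls F12, and methylation as in step 11 gives its 4-O-methyl ether F13.
- CuI (copper monoiodide), picolinic acid and K3PO4 in DMSO at 90 °C close the ether (Ullmann-type coupling) to the depsidone dimethyl acetal F14, and hydrolysis as in step 12 gives 21.

Step 15. The catalyst may discriminate poorly between the lactol enantiomers, or racemisation of the lactol may be too slow relative to acylation, so that the acylal forms with low enantiomeric purity. Fallback, from 23 and back at 24: propanoic anhydride with 4-(dimethylamino)pyridine gives the racemic acylal, a 1:1 mixture of 24 and its enantiomer, the (S)-O-propanoyl lactol silyl ether F15. Preparative chromatography on a chiral stationary phase separates them. F15 is returned to 23 by lipase alcoholysis as in step 17 and left to racemise with Et3N, then recycled.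

Step 17. The enzyme may not accept the crowded acylal next to the diaryl ether, or the freed lactol may racemise during the slow reaction. Fallback, from 23 and back at 26, without any acylal: HF·pyridine removes the silyl group from racemic 23 to give the racemic lactol, a 1:1 mixture of 26 and its enantiomer, the (S)-lactol F16. The two are separated by supercritical-fluid chromatography on a chiral stationary phase with a neutral eluent; F16 is racemised with Et3N and recycled.

Further compounds

F1 | step 10 | 7-hydroxy-2,2,5-trimethyl-8-({[tri(propan-2-yl)silyl]oxy}methyl)-4H-1,3-benzodioxin-4-one | Cc1cc(O)c(CO[Si](C(C)C)(C(C)C)C(C)C)c2OC(C)(C)OC(=O)c12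
F2 | step 10 | 7-methoxy-2,2,5-trimethyl-8-({[tri(propan-2-yl)silyl]oxy}methyl)-4H-1,3-benzodioxin-4-one | Cc1cc(OC)c(CO[Si](C(C)C)(C(C)C)C(C)C)c2OC(C)(C)OC(=O)c12
F3 | step 1 | [(2,2-dimethyl-6-methylidene-6H-1,3-dioxin-4-yl)oxy]trimethylsilane | C=C1C=C(O[Si](C)(C)C)OC(C)(C)O1
F4 | step 1 | 6-(2-hydroxyethyl)-2,2-dimethyl-4H-1,3-dioxin-4-one | OCCC1=CC(=O)OC(C)(C)O1
F5 | step 3 | N-methoxy-N-methyl-2-(2-methyl-1,3-dioxolan-2-yl)acetamide | CON(C)C(=O)CC1(C)OCCO1
F6 | step 3 | 2,2-dimethyl-6-[4-(2-methyl-1,3-dioxolan-2-yl)-3-oxo-1-{[tri(propan-2-yl)silyl]oxy}butan-2-yl]-4H-1,3-dioxin-4-one | CC1(CC(=O)C(CO[Si](C(C)C)(C(C)C)C(C)C)C2=CC(=O)OC(C)(C)O2)OCCO1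
F7 | step 13 | prop-2-en-1-yl 5-bromo-2,4-dihydroxy-3-methylbenzoate | C=CCOC(=O)c1cc(Br)c(O)c(C)c1O
F8 | step 13 | prop-2-en-1-yl 5-bromo-2-hydroxy-4-(methoxymethoxy)-3-methylbenzoate | C=CCOC(=O)c1cc(Br)c(OCOC)c(C)c1O
F9 | step 13 | prop-2-en-1-yl 5-bromo-4-(methoxymethoxy)-3-methyl-2-(prop-2-en-1-yloxy)benzoate | C=CCOC(=O)c1cc(Br)c(OCOC)c(C)c1OCC=C
F10 | step 13 | prop-2-en-1-yl 5-bromo-6-formyl-4-(methoxymethoxy)-3-methyl-2-(prop-2-en-1-yloxy)benzoate | C=CCOC(=O)c1c(C=O)c(Br)c(OCOC)c(C)c1OCC=C
F11 | step 13 | prop-2-en-1-yl 5-bromo-6-(dimethoxymethyl)-4-hydroxy-3-methyl-2-(prop-2-en-1-yloxy)benzoate | C=CCOC(=O)c1c(C(OC)OC)c(Br)c(O)c(C)c1OCC=C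
F12 | step 13 | prop-2-en-1-yl 5-bromo-4-{[2,4-dihydroxy-6-methyl-3-({[tri(propan-2-yl)silyl]oxy}methyl)benzoyl]oxy}-6-(dimethoxymethyl)-3-methyl-2-(prop-2-en-1-yloxy)benzoate | Cc1cc(O)c(CO[Si](C(C)C)(C(C)C)C(C)C)c(O)c1C(=O)Oc1c(C)c(OCC=C)c(C(=O)OCC=C)c(C(OC)OC)c1Br
F13 | step 13 | prop-2-en-1-yl 5-bromo-6-(dimethoxymethyl)-4-{[2-hydroxy-4-methoxy-6-methyl-3-({[tri(propan-2-yl)silyl]oxy}methyl)benzoyl]oxy}-3-methyl-2-(prop-2-en-1-yloxy)benzoate | Cc1cc(OC)c(CO[Si](C(C)C)(C(C)C)C(C)C)c(O)c1C(=O)Oc1c(C)c(OCC=C)c(C(=O)OCC=C)c(C(OC)OC)c1Br
F14 | step 13 | prop-2-en-1-yl 6-(dimethoxymethyl)-3-methoxy-1,9-dimethyl-11-oxo-8-(prop-2-en-1-yloxy)-4-({[tri(propan-2-yl)silyl]oxy}methyl)-11H-dibenzo[b,e][1,4]dioxepine-7-carboxylate | COc1cc(C)c2c(c1CO[Si](C(C)C)(C(C)C)C(C)C)Oc1c(c(C)c(OCC=C)c(C(=O)OCC=C)c1C(OC)OC)OC2=O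
F15 | step 15 | (S)-O-propanoyl lactol silyl ether (enantiomer of 24) | COc1cc(C)c2c(c1CO[Si](C(C)C)(C(C)C)C(C)C)Oc1c(c(C)c(O)c3c1[C@@H](OC(=O)CC)OC3=O)OC2=O
F16 | step 17 | (S)-lactol (enantiomer of 26) | COc1cc(C)c2c(c1CO)Oc1c(c(C)c(O)c3c1[C@@H](O)OC3=O)OC2=O
A1 | alternative 1 | depsidone formyl methyl ester acetate | COc1cc(C)c2c(c1COC(C)=O)Oc1c(c(C)c(O)c(C(=O)OC)c1C=O)OC2=O
A2 | alternative 1 | diaryl ether carboxylic acid with free ring B phenol | COc1cc(C)c(C(=O)O)c(Oc2cc(C)c(O)c(C(=O)OC)c2C=O)c1COC(C)=O
A3 | alternative 1 | spiro quinone monoketal lactone | COc1cc(C)c2C(=O)OC3(C=C(C)C(=O)C(C(=O)OC)=C3C=O)Oc2c1COC(C)=O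
A4 | alternative 2 | diaryl ether with complete ring B | CC(C)(C)OC(=O)c1c(C)cc(OC)c(CO[Si](C)(C)C(C)(C)C)c1Oc1c(O)c(C)c(O)c(C(=O)OC)c1C(OCC)OCC
A5 | alternative 2 | 1-aryloxy-2,4-bis(trimethylsilyloxy)-4-methoxy-3-methylbutadiene on the ring A oxygen | CC(C)(C)OC(=O)c1c(C)cc(OC)c(CO[Si](C)(C)C(C)(C)C)c1OC=C(O[Si](C)(C)C)C(C)=C(OC)O[Si](C)(C)C
A6 | alternative 2 | methyl 4,4-diethoxybut-2-ynoate | CCOC(OCC)C#CC(=O)OC
A7 | alternative 3 | protected depsidone with rings A and C formed | COc1cc(C)c2c(c1CO[Si](C)(C)C(C)(C)C)Oc1c(c(C)c(OCOC)c(C(=O)OC(C)(C)C)c1C(OC)OC)OC2=O
A8 | alternative 3 | ring B diyne (aryl ynol ether and but-2-ynoate ester) | CC#CC(=O)Oc1c(C)c(OCOC)c(C(=O)OC(C)(C)C)c(C(OC)OC)c1OC#CCO[Si](C)(C)C(C)(C)C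
A9 | alternative 3 | methoxyethyne | COC#C
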